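(Its constants belong to no real substance; the run is a simulation.)

Write the balance first: free catalyst plus idle complex always equals the catalyst charged, and the added ligand enters no other step, so at one temperature c(free catalyst) stays one number for the whole run.

| setting | birch | larch | elm | oak |
|---|---|---|---|---|
| left-handed substrate | 0.83 M | 0.83 M | 0.83 M | 0.83 M |
| reagent | 1.20 equiv | 1.20 equiv | 1.20 equiv | 1.20 equiv |
| catalyst | 0.1 mol% | 0.1 mol% | 0.1 mol% | 0.1 mol% |
| added ligand | 4.0 mM | 4.0 mM | 4.0 mM | 4.0 mM |
| right-handed substrate | 0.83 M | 0.83 M | 0.83 M | 0.83 M |
| temperature | 20 °C | 110 °C | 80 °C | 50 °C |
| time | 6.0 min | 6.0 min | 6.0 min | 6.0 min |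

- the best flask by amount of left-handed product, in percent of the left-handed substrate and right-handed substrate together charged; "all alike" if 1.5 percentage points covers them all (birch / larch / elm / oak / all alike)
- amount of left-handed product at the end, in percent of the left-handed substrate and right-handed substrate together charged, birch
- amount of left-handed product at the end, in percent of the left-handed substrate and right-handed substrate together charged, larch
- amount of left-handed product at the end, in percent of the left-handed substrate and right-handed substrate together charged, elm
- amount of left-handed product at the end, in percent of the left-handed substrate and right-handed substrate together charged, oak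

- catalyst is single-handed; left-handed substrate and right-handed substrate are mirror images of each other, charged as a racemate, each of them at the stated concentration
- the list of constants is for 50 °C, to be carried to other temperatures by the activation energies and enthalpies

    reagent + catalyst + right-handed substrate → catalyst + right-handed product (k1 = 0.27 L² mol⁻² s⁻¹, Ea1 = 52.0 kJ mol⁻¹)
    catalyst + added ligand ⇌ idle complex, settled at all times (K2 = 640 L mol⁻¹, ΔH2 = −54.0 kJ mol⁻¹)
    reagent + catalyst + left-handed substrate → catalyst + left-handed product (k3 = 0.80 L² mol⁻² s⁻¹, Ea3 = 55.0 kJ mol⁻¹)
    (constants at 50 °C)

Now work with the fraction of left-handed substrate left and not with the product. While c(reagent) stays near its charge the left-handed step is pseudo-first-order, and the fraction left is exp(−x), with x = k·c(free catalyst)·c(reagent)·t. The product, counted on both substrates, is half of the fraction consumed.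

Take birch, with the left-handed step alone and all of its 0.830 mM of catalyst free. The rate constant carried to 20 °C is 0.0985 L² mol⁻² s⁻¹, so x is 0.0293 and the product is 1.44%.

Add the idle complex. At 20 °C the balance constant is 5010 L mol⁻¹, and solving the balance with 4.0 mM of added ligand leaves 0.0485 mM free in birch, 5.84% of the charge. So birch has 0.00171 as its exposure, minus the logarithm of the fraction of left-handed substrate left at the end. The product drops to 0.0856%, less than before.

Add the right-handed step. Together the two steps spend 0.197% of the reagent in birch, so holding c(reagent) constant leaves my number standing.

In larch the same reckoning stops. The balance constant falls to 27.5 L mol⁻¹, which leaves 0.749 mM free, and the exposure at constant reagent is 5.30, 3099 times that of birch. With a selectivity factor of 3.53 the two steps would ask for 88.6% of the substrates, while the reagent charge covers 60.0%, less. So c(reagent) does not stay near its charge in larch, where the reagent is the limiting reagent, and I commit to 0.0856% for birch and to more product in larch, without a number for larch.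

The forecast names larch as best, with 0.086% for birch, 38.6% for larch, 23.5% for elm and 3.44% for oak, on the ground that “conversion climbs steeply with temperature”.

The simulation gives 0.0855% for birch, 38.6% for larch, 23.5% for elm and 3.45% for oak, with larch best. Carry the exposure to the neighbour, birch with 0.06 mol% of catalyst, which charges 0.498 mM. The balance leaves 0.0267 mM free, 5.36% of that charge, so the exposure is 9.42 × 10⁻⁴ and the reckoned product is 0.0471%. The simulated neighbour holds 0.0471% of left-handed product.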